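The numbers are invented; no experiment stands behind them.

The pitfall is to go by the clock: alder runs twice as long as elm, and that looks as if it must change the chains.

- elm: X 0.073 M; J 0.5 mol%; time 4.0 min
- alder: X 0.073 M; J 0.5 mol%; time 8.0 min

    X + Q → E + Q, rate k1*[Q]*[X] (k1 = 370 M⁻¹ s⁻¹)
    J → D (k2 = 0.0020 s⁻¹)
    X + D → Q + E (k3 = 0.33 M⁻¹ s⁻¹)

1. which of the two ends with the longer chains by the average number of monomer units in a chain (chains begun, living or dead) ("neither" if they lie within 10 %) (elm / alder / neither)
2. average number of monomer units in a chain (chains begun, living or dead) at the end, elm
3. average number of monomer units in a chain (chains begun, living or dead) at the end, alder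

- the average divides the monomer in chains by the number of chains begun, living and dead together
- run time (elm): 4.0 min

The scheme has no step that consumes Q, so c_Q counts the chains begun.

First I ask how fast chains begin. Each flask charges 3.65 × 10⁻⁴ M of J, whose lifetime of 8.33 min is far longer than the 0.692 min of D at the charged c_X. At the start J releases D at 7.30 × 10⁻⁷ M s⁻¹, which I call the feed. D stands between J and Q, so I use the feed as a scale for the growth of c_Q, not as its course.

Next I ask how long X lasts on that scale, taking c_Q as the feed times the time. Integrating the propagation rate on this assumption, c_X falls by one factor e at the square root of two over the propagation constant times the feed, 1.43 min. This is the run-out time. It is shorter than the lifetime of J, so the release of D from J holds up to it. The lifetime of D at the charged c_X is about half of it, so the lag at D is not small and the run-out time is a scale, too.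

Last I ask where the flasks stop. Elm stops at 2.79 run-out times and alder at 5.58, both beyond it. So I estimate the chains begun as the feed times the run-out time, 6.28 × 10⁻⁵ M, for each flask. That gives 1160 for elm and 1160 for alder, and my answer is neither.

The forecast says 1080 for elm, 1077 for alder and neither, on the ground that “Chains are therefore begun gradually, and monomer runs out before most of the initiator has reacted.”

The simulation gives 1090 for elm and 1080 for alder, so neither.

Elm ends with c_Q at 6.50 × 10⁻⁵ M and alder with 6.79 × 10⁻⁵ M, against my 6.28 × 10⁻⁵ M. Alder keeps 0.0082 % of its X and 38 % of its J, so X is the limiting reagent there. The neighbouring flask is alder with 0.029 M of X. Its feed is 2.90 × 10⁻⁷ M s⁻¹ and its run-out time 2.28 min, so this neighbour stops at 3.52 run-out times, and the same reckoning gives a length of 732. The simulated neighbour ends at 788, with 1.74 % of its X left.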